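Ring B (C5–C10, clerodane numbering) is disconnected across C8–C9 and C5–C10. An acyclic bis-enone carrying a cis-acetonide from D-erythronolactone is turned into its (Z)-2-silyloxytriene, and a magnesium-chelated intramolecular Diels–Alder reaction onto the (E)-β,β-disubstituted enone lets C8 attack quaternary C9, closing ring B, while C5–C10 closes ring A. The step exploits the C7 oxygen of ring B (latent silyl enol ether, para to C10), its flanking C8 methine, and the cis A/B fusion (H-10/CH3-19), and sets C5, C8, C9 and C10 at once. The acetonide steers the face and later unveils the ring-A diosphenol and exocyclic enone.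

Key step: step 11

Remark on numbering: C1 = ring-A vinylic CH, C2 = C–OH, C3 = C=O, C4 = C(=CH2) (methylene C18), C5 = angular C–CH3 (C19), C6 = CH2, C7 = CH–OAc, C8 = CH–CH3 (C17), C9 = quaternary C (CH3 = C20, side chain C11–C16), C10 = ring-fusion CH.
Assumption: carbinol centres that are later oxidised or eliminated (C7 in 10 and 15, the anomeric carbon of 12, C1 in 17 and 21–26) are carried as epimer mixtures.

Step 1
Reactants: 1 hex-5-yn-2-one; 2 tert-butyl 2-(diethoxyphosphoryl)acetate
Product: 3 tert-butyl (E)-3-methylhept-2-en-6-ynoate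
Conditions: NaH, THF, 0 → 23 °C
Reagents that add atoms: none
Why: Horner–Wadsworth–Emmons olefination of the methyl ketone should favour the (E)-enoate (chain trans to the ester), and the tert-butyl ester is chosen to last until the acidic unmasking in step 15.

Step 2
Reactants: 3 tert-butyl (E)-3-methylhept-2-en-6-ynoate
Product: 5 tert-butyl (2E,6E)-7-iodo-3,6-dimethylhepta-2,6-dienoate, via alkenylalane 4 (not isolated)
Conditions: Me3Al, Cp2ZrCl2 (cat.), H2O (1 equiv), CH2Cl2, −23 °C; then I2, THF, −23 → 0 °C
Reagents that add atoms: trimethylaluminium, C[Al](C)C; iodine, II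
Why: Negishi carboalumination adds CH3 and aluminium syn across the terminal alkyne (CH3 to the internal carbon) and iodinolysis with retention should give the (E)-iodide with iodine cis to the new methyl (C20), the hindered tert-butyl enoate being expected to resist Me3Al at this temperature.

Step 3
Reactants: 6 hex-4-yn-3-ol (racemic)
Product: 10 (E)-5-iodohex-4-en-3-ol, via silyl ether 7 (not isolated), via alkenylzirconocene 8 (not isolated), via iodo silyl ether 9 (not isolated)
Conditions: TMSCl, Et3N, THF, 0 °C (filter); Cp2Zr(H)Cl, THF, 50 °C; I2, 0 °C; then 1 M HCl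
Reagents that add atoms: iodine, II
Why: After temporary silylation, syn-hydrozirconation should place zirconium on the less hindered methyl-bearing alkyne carbon, and iodinolysis with retention followed by acidic desilylation should give the iodide with iodine trans to the carbinol carbon (future C4 trans to C7).

Step 4
Reactants: 11 2,3-O-isopropylidene-D-erythronolactone
Product: 12 2,3-O-isopropylidene-D-erythrofuranose (lactol, anomer mixture)
Conditions: DIBAL-H, CH2Cl2, −78 °C
Reagents that add atoms: none
Why: Partial reduction of a lactone to the lactol at low temperature is standard and leaves the cis-acetonide untouched.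

Step 5
Reactants: 12 2,3-O-isopropylidene-D-erythrofuranose
Product: 13 [(4R,5S)-5-ethynyl-2,2-dimethyl-1,3-dioxolan-4-yl]methanol
Conditions: dimethyl (1-diazo-2-oxopropyl)phosphonate, K2CO3, MeOH, 0 → 23 °C
Reagents that add atoms: dimethyl (1-diazo-2-oxopropyl)phosphonate, CC(=O)C(=[N+]=[N-])P(=O)(OC)OC
Why: Ohira–Bestmann homologation of the open aldehyde form should give the terminal alkyne (C4≡C18) with the two dioxolane stereocentres (future C2 and C3) carried over from the chiral pool.

Step 6
Reactants: 13 [(4R,5S)-5-ethynyl-2,2-dimethyl-1,3-dioxolan-4-yl]methanol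
Product: 14 [(4R,5S)-2,2-dimethyl-5-[1-(4,4,5,5-tetramethyl-1,3,2-dioxaborolan-2-yl)ethenyl]-1,3-dioxolan-4-yl]methanol
Conditions: B2pin2, (SIMes)CuCl (cat.), NaOtBu (cat.), MeOH, THF, 23 °C
Reagents that add atoms: bis(pinacolato)diboron, CC1(C)OB(OC1(C)C)B1OC(C)(C)C(C)(C)O1
Why: Copper–boryl addition with an N-heterocyclic carbene ligand to terminal propargylic ethers is known to place boron on the internal carbon (α-selective protoboration), giving the 1,1-disubstituted alkenylboronate that carries the future exocyclic methylene.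

Step 7
Reactants: 14 alkenylboronate; 10 (E)-5-iodohex-4-en-3-ol
Product: 15 (4E)-6-[(4S,5R)-5-(hydroxymethyl)-2,2-dimethyl-1,3-dioxolan-4-yl]-5-methylhepta-4,6-dien-3-ol (triene diol, C7 epimers)
Conditions: Pd(dppf)Cl2 (cat.), Cs2CO3, THF/H2O, 50 °C
Reagents that add atoms: none
Why: Suzuki–Miyaura coupling proceeds with retention at both sp2 carbons and should join C4 to C5, with C4 trans to C7.

Step 8
Reactants: 15 triene diol
Product: 16 (4S,5S)-2,2-dimethyl-5-[(3E)-3-methyl-5-oxohepta-1,3-dien-2-yl]-1,3-dioxolane-4-carbaldehyde (keto aldehyde)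
Conditions: Dess–Martin periodinane, NaHCO3, CH2Cl2, 0 → 23 °C
Reagents that add atoms: none
Why: Dess–Martin oxidation should convert the allylic secondary alcohol into the ethyl dienone and the primary alcohol into the C1 aldehyde in one buffered, non-epimerising operation.

Step 9
Reactants: 16 keto aldehyde; 5 tert-butyl (2E,6E)-7-iodo-3,6-dimethylhepta-2,6-dienoate
Product: 17 C1 allylic alcohol (C1 epimers) with the full C1–C20 chain
Conditions: CrCl2, NiCl2 (cat.), DMSO, 23 °C
Reagents that add atoms: none
Why: Nozaki–Hiyama–Kishi coupling is selective for the aldehyde over the enone and the ester and transfers the (E)-alkenyl group with retention.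

Step 10
Reactants: 17 C1 allylic alcohol
Product: 18 bis-enone (C7 ethyl dienone and C1 (E)-enone flanking the cis-acetonide)
Conditions: Dess–Martin periodinane, NaHCO3, CH2Cl2, 0 °C
Reagents that add atoms: none
Why: Dess–Martin oxidation of the allylic alcohol should give the (E)-enone dienophile without double-bond isomerisation or epimerisation at the α-alkoxy carbon C2.

Step 11
Reactants: 18 bis-enone
Product: 20 cis-fused Diels–Alder adduct (C1 ketone, 2,3-acetonide, C4 exocyclic methylene, C6=C7 TBS enol ether; C5, C8, C9, C10 as in the target), via silyloxytriene 19 (not isolated)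
Conditions: TBSOTf, Et3N, CH2Cl2, −78 °C; then MgBr2·OEt2, −78 → 0 °C
Reagents that add atoms: tert-butyldimethylsilyl triflate, CC(C)(C)[Si](C)(C)OS(=O)(=O)C(F)(F)F
Why: Soft enolization should silylate only the ethyl ketone (its α-CH2 is the sole unhindered α-position; C2–H is tertiary and held in the dioxolane) to give the (Z)-silyloxytriene 19, and MgBr2 chelated between the C1 carbonyl and the dioxolane oxygen on C2 then promotes a normal-demand intramolecular Diels–Alder reaction, the closest known type being Lewis-acid-promoted cycloadditions of 2-silyloxydienes onto tethered enones (decatrienones). The cycloaddition is asynchronous, the nucleophilic terminus C8 bonding first to the β-carbon C9: ring B closes as the six-membered [4+2] ring through C8–C9 and C5–C10, and ring A closes as the fused tether ring through C5–C10. C9 and C10 follow from the (E)-dienophile, C8 from the (Z)-enol ether and C5 from the (E)-C5=C6 bond (tether outside, CH3-19 inside, so the diene can still reach the s-cis form). The cis ring fusion (H-10 cis to CH3-19) follows from the tether carbonyl lying endo under the diene in a boat-like tether, the arrangement favoured when the activating carbonyl is part of the tether. The absolute sense comes from the acetonide: in the chelate the C2–O bond eclipses C1=O, so the chain through C3 can reach only the enone face that places H-2 and H-10 cis, and the cis-dioxolane fits the nearly eclipsed C2–C3 bond of this transition state. The step needs periselectivity (the alternative C18=C4–C5=C6 diene could only close to a bridgehead alkene), regioselective enolization and endo/facial selectivity, which the short carbonyl-containing tether and the chelate are expected to secure.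

Step 12
Reactants: 20 Diels–Alder adduct
Product: 22 C1-hydroxy C7-ketone, via C1 alcohol silyl enol ether 21 (not isolated)
Conditions: NaBH4, MeOH/CH2Cl2, −40 °C; then 1 M HCl, THF, 0 °C
Reagents that add atoms: none
Why: Borohydride should reduce only the C1 ketone while C7 is masked as the silyl enol ether, and brief aqueous acid then hydrolyses the enol ether to the C7 ketone without touching the acetonide or the tert-butyl ester.

Step 13
Reactants: 22 C1-hydroxy C7-ketone
Product: 23 C1,C7-diol (7β-OH, equatorial, trans to CH3-17)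
Conditions: Al(OiPr)3, iPrOH, acetone (cat.), toluene, 80 °C
Reagents that add atoms: none
Why: Meerwein–Ponndorf–Verley reduction under equilibrating conditions should give the thermodynamically preferred equatorial 7β-alcohol, whereas kinetic hydride attack from the convex β-face would be expected to give the axial 7α-epimer (syn-axial to C4 and CH3-20).

Step 14
Reactants: 23 C1,C7-diol
Product: 24 C1,C7-diacetate
Conditions: Ac2O, DMAP, pyridine, 23 °C
Reagents that add atoms: acetic anhydride, CC(=O)OC(C)=O
Why: DMAP-catalysed acetylation installs the C7 acetate of the target and turns C1–OH into the leaving group for the final elimination.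

Step 15
Reactants: 24 C1,C7-diacetate
Product: 25 C2,C3-diol carboxylic acid
Conditions: TFA/CH2Cl2/H2O, 0 °C
Reagents that add atoms: none
Why: Aqueous trifluoroacetic acid should cleave the acetonide and the tert-butyl ester together while the secondary acetates are stable to acid.

Step 16
Reactants: 25 C2,C3-diol carboxylic acid
Product: 27 target CNP0192653.1, via ketol 26 (not isolated)
Conditions: IBX, DMSO, 23 °C; then iPr2NEt, 0 → 23 °C
Reagents that add atoms: none
Why: IBX oxidises 1,2-diols to α-ketols without C–C cleavage, the allylic C3–OH being the more reactive site, and the resulting β-acetoxy ketone should lose acetic acid from C1 by E1cB to give the diosphenol next to the exocyclic enone (oxidation at C2 instead should converge on the same product through the enediol).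

Compound list
1 | hex-5-yn-2-one | CC(=O)CCC#C | starting material
2 | tert-butyl 2-(diethoxyphosphoryl)acetate | CCOP(=O)(OCC)CC(=O)OC(C)(C)C | starting material
3 | tert-butyl (E)-3-methylhept-2-en-6-ynoate | C#CCC/C(C)=C/C(=O)OC(C)(C)C | intermediate
4 | tert-butyl (2E,6E)-7-(dimethylalumanyl)-3,6-dimethylhepta-2,6-dienoate (alkenylalane) | C[Al](C)/C=C(C)/CC/C(C)=C/C(=O)OC(C)(C)C | intermediate
5 | tert-butyl (2E,6E)-7-iodo-3,6-dimethylhepta-2,6-dienoate | I/C=C(C)/CC/C(C)=C/C(=O)OC(C)(C)C | intermediate
6 | hex-4-yn-3-ol (racemic) | CCC(O)C#CC | starting material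
7 | (hex-4-yn-3-yloxy)trimethylsilane | CCC(O[Si](C)(C)C)C#CC | intermediate
8 | (E)-alkenylzirconocene chloride from 7 (Zr on the methyl-bearing carbon; cyclopentadienyl rings drawn σ-bound) | CCC(O[Si](C)(C)C)/C=C(C)/[Zr](Cl)(C1C=CC=C1)C1C=CC=C1 | intermediate
9 | (E)-5-iodo-3-(trimethylsilyloxy)hex-4-ene | CCC(O[Si](C)(C)C)/C=C(C)/I | intermediate
10 | (E)-5-iodohex-4-en-3-ol | CCC(O)/C=C(C)/I | intermediate
11 | 2,3-O-isopropylidene-D-erythronolactone, (3aR,6aR) | O=C1OC[C@H]2OC(C)(C)O[C@@H]12 | starting material
12 | 2,3-O-isopropylidene-D-erythrofuranose (anomer mixture) | OC1OC[C@H]2OC(C)(C)O[C@@H]12 | intermediate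
13 | [(4R,5S)-5-ethynyl-2,2-dimethyl-1,3-dioxolan-4-yl]methanol | OC[C@H]1OC(C)(C)O[C@H]1C#C | intermediate
14 | [(4R,5S)-2,2-dimethyl-5-[1-(4,4,5,5-tetramethyl-1,3,2-dioxaborolan-2-yl)ethenyl]-1,3-dioxolan-4-yl]methanol | OC[C@H]1OC(C)(C)O[C@H]1C(=C)B1OC(C)(C)C(C)(C)O1 | intermediate
15 | (4E)-6-[(4S,5R)-5-(hydroxymethyl)-2,2-dimethyl-1,3-dioxolan-4-yl]-5-methylhepta-4,6-dien-3-ol (C7 epimers) | CCC(O)/C=C(C)/C(=C)[C@@H]1OC(C)(C)O[C@@H]1CO | intermediate
16 | (4S,5S)-2,2-dimethyl-5-[(3E)-3-methyl-5-oxohepta-1,3-dien-2-yl]-1,3-dioxolane-4-carbaldehyde | CCC(=O)/C=C(C)/C(=C)[C@@H]1OC(C)(C)O[C@@H]1C=O | intermediate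
17 | C1 allylic alcohol (C1 epimers): tert-butyl ester of the C1-hydroxy seco-chain, (E)-C5=C6, (E)-C9=C10, (E)-C13=C14, 2,3-cis-acetonide | CCC(=O)/C=C(C)/C(=C)[C@@H]1OC(C)(C)O[C@@H]1C(O)/C=C(C)/CC/C(C)=C/C(=O)OC(C)(C)C | intermediate
18 | bis-enone: C1 ketone analogue of 17 | CCC(=O)/C=C(C)/C(=C)[C@@H]1OC(C)(C)O[C@@H]1C(=O)/C=C(C)/CC/C(C)=C/C(=O)OC(C)(C)C | intermediate
19 | (Z)-C7-silyloxytriene of 18 (TBS enol ether, C17 cis to O) | C/C=C(O[Si](C)(C)C(C)(C)C)/C=C(C)/C(=C)[C@@H]1OC(C)(C)O[C@@H]1C(=O)/C=C(C)/CC/C(C)=C/C(=O)OC(C)(C)C | intermediate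
20 | cis-decalin Diels–Alder adduct: C1 ketone, 2α,3α-acetonide, C4=CH2, C6=C7 TBS enol ether, tert-butyl ester | C=C1[C@@H]2OC(C)(C)O[C@@H]2C(=O)[C@@H]3[C@@](C)(CC/C(C)=C/C(=O)OC(C)(C)C)[C@H](C)C(O[Si](C)(C)C(C)(C)C)=C[C@]13C | intermediate
21 | C1 alcohol of 20 (C1 epimers), enol ether intact | C=C1[C@@H]2OC(C)(C)O[C@@H]2C(O)[C@@H]3[C@@](C)(CC/C(C)=C/C(=O)OC(C)(C)C)[C@H](C)C(O[Si](C)(C)C(C)(C)C)=C[C@]13C | intermediate
22 | C1-hydroxy C7-ketone | C=C1[C@@H]2OC(C)(C)O[C@@H]2C(O)[C@@H]3[C@@](C)(CC/C(C)=C/C(=O)OC(C)(C)C)[C@H](C)C(=O)C[C@]13C | intermediate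
23 | C1,C7-diol (7β-OH) | C=C1[C@@H]2OC(C)(C)O[C@@H]2C(O)[C@@H]3[C@@](C)(CC/C(C)=C/C(=O)OC(C)(C)C)[C@H](C)[C@@H](O)C[C@]13C | intermediate
24 | C1,C7-diacetate | C=C1[C@@H]2OC(C)(C)O[C@@H]2C(OC(C)=O)[C@@H]3[C@@](C)(CC/C(C)=C/C(=O)OC(C)(C)C)[C@H](C)[C@@H](OC(C)=O)C[C@]13C | intermediate
25 | C2,C3-diol carboxylic acid (C1,C7-diacetate) | C=C1[C@H](O)[C@H](O)C(OC(C)=O)[C@@H]2[C@@](C)(CC/C(C)=C/C(=O)O)[C@H](C)[C@@H](OC(C)=O)C[C@]12C | intermediate
26 | C3-keto C2-hydroxy C1-acetoxy acid (α-ketol) | C=C1C(=O)[C@H](O)C(OC(C)=O)[C@@H]2[C@@](C)(CC/C(C)=C/C(=O)O)[C@H](C)[C@@H](OC(C)=O)C[C@]12C | intermediate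
27 | CNP0192653.1 | C=C1C(=O)C(O)=C[C@@H]2[C@@](C)(CC/C(C)=C/C(=O)O)[C@H](C)[C@@H](OC(C)=O)C[C@]12C | target

Total step count: 16. Longest linear sequence: 13 steps (steps 4–16, from 11).

Steps most likely to fail

1. Step 11. The soft enolization may also touch the C1 enone (γ-deprotonation or epimerisation at C2). The cycloaddition may be slow because two quaternary carbons form, or may stop after the first C8–C9 bond. Facial selectivity may erode if the magnesium chelate is not maintained. Fallback: starting from 18, an anionic intramolecular double Michael reaction (LiHMDS, THF, −78 → 0 °C, acetic acid quench) uses the lithium cross-conjugated dienolate of the ethyl ketone, which should add through C8 to C9 and then close C10 onto C5 under lithium chelation, giving the diketone F1. Meerwein–Ponndorf–Verley reduction of both ketones of F1 (Al(OiPr)3, iPrOH, toluene, 80 °C) comes back to the route at 23.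

2. Step 13. Equilibration may be incomplete, leaving the kinetic axial alcohol, or the aluminium enolate may epimerise C8. Fallback: starting from 22, kinetic reduction (NaBH4, MeOH, 0 °C, 1 M HCl work-up) should give the 7α-epimer F2. Redox-neutral epimerisation of the secondary alcohol with a ruthenium hydrogen-transfer catalyst ((η5-C5Ph5)Ru(CO)2Cl, KOtBu, toluene, 23–60 °C) should then drain F2 to the equatorial alcohol and comes back at 23.

3. Step 16. Over-oxidation of the ketol to the 1,2-dione, acetate migration from O1 to O2 during step 15, or Michael addition to the new exocyclic enone may intervene. Fallback: starting from 24, aqueous acetic acid (40 °C) should remove only the acetonide to give the diol tert-butyl ester F3. The dibutylstannylene acetal F4 (Bu2SnO, toluene, reflux) is oxidised with Br2 (CH2Cl2, 23 °C) to the ketol ester F5, a mono-oxidation that cannot go on to the dione. Et3N then eliminates acetic acid to the diosphenol tert-butyl ester F6, and TFA/CH2Cl2 (0 °C) cleaves the ester and comes back at 27.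

Further compounds
F1 | step 11 | C1,C7-diketone cis-decalin (acetonide, tert-butyl ester) | C=C1[C@@H]2OC(C)(C)O[C@@H]2C(=O)[C@@H]3[C@@](C)(CC/C(C)=C/C(=O)OC(C)(C)C)[C@H](C)C(=O)C[C@]13C
F2 | step 13 | 7α-epimer of diol 23 | C=C1[C@@H]2OC(C)(C)O[C@@H]2C(O)[C@@H]3[C@@](C)(CC/C(C)=C/C(=O)OC(C)(C)C)[C@H](C)[C@H](O)C[C@]13C
F3 | step 16 | C2,C3-diol tert-butyl ester (C1,C7-diacetate) | C=C1[C@H](O)[C@H](O)C(OC(C)=O)[C@@H]2[C@@](C)(CC/C(C)=C/C(=O)OC(C)(C)C)[C@H](C)[C@@H](OC(C)=O)C[C@]12C
F4 | step 16 | 2,3-O-dibutylstannylene acetal of F3 | C=C1[C@@H]2O[Sn](CCCC)(CCCC)O[C@@H]2C(OC(C)=O)[C@@H]3[C@@](C)(CC/C(C)=C/C(=O)OC(C)(C)C)[C@H](C)[C@@H](OC(C)=O)C[C@]13C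
F5 | step 16 | C3-keto C2-hydroxy C1-acetoxy tert-butyl ester | C=C1C(=O)[C@H](O)C(OC(C)=O)[C@@H]2[C@@](C)(CC/C(C)=C/C(=O)OC(C)(C)C)[C@H](C)[C@@H](OC(C)=O)C[C@]12C
F6 | step 16 | tert-butyl ester of the target | C=C1C(=O)C(O)=C[C@@H]2[C@@](C)(CC/C(C)=C/C(=O)OC(C)(C)C)[C@H](C)[C@@H](OC(C)=O)C[C@]12C
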